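**Assumption:** the SMILES is taken as authoritative. It encodes the target: upper unit 2R,3S (2,3-trans) with the C4 aryl cis to the 3-OH (4β), lower unit 2S,3S (2,3-cis), linked C4→C6. Compounds 1 and 2 are taken as commercially available.

## Retrosynthetic overview

1. Target ⇒ O-debenzylation ⇒ interflavan C4–C6 bond, made by a chiral Brønsted acid-controlled, 4β-selective Friedel–Crafts coupling of a 4-methoxyflavan electrophile with free ent-epifisetinidol.
2. Both halves come from one (2R,3S)-tri-O-benzylfisetinidol: DDQ oxidation at C4 gives the electrophile; debenzylation and thermodynamic C2 epimerisation give the (2S,3S) nucleophile.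
3. Ring C of that monomer ⇒ invertive 6-endo phenol–epoxide closure of an (S,S)-epoxide from a ketone-catalysed (Shi) epoxidation, which sets the first stereocentres.
4. (E)-1,3-Diarylpropene ⇒ reductive deoxygenation of a 2'-hydroxychalcone ⇒ Claisen–Schmidt condensation of two achiral benzyl-protected aromatics.
5. Ring order: rings A and B come with the starting materials; the pyran ring C is the only ring formed, once, and serves both flavan units.

## Route

**Step 1**
Reactants: 1 1-[4-(benzyloxy)-2-hydroxyphenyl]ethan-1-one; 2 3,4-bis(benzyloxy)benzaldehyde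
Product: 3 (E)-1-[4-(benzyloxy)-2-hydroxyphenyl]-3-[3,4-bis(benzyloxy)phenyl]prop-2-en-1-one
Conditions: KOH, EtOH, rt
Reagents that add atoms: none
Why: Claisen–Schmidt (crossed aldol) condensation of the acetophenone enolate with a non-enolisable aldehyde, then E1cB dehydration to the favoured (E)-enone; no stereocentre is formed.

**Step 2**
Reactants: 3 (E)-2'-hydroxychalcone
Product: 6 (E)-5-(benzyloxy)-2-{3-[3,4-bis(benzyloxy)phenyl]prop-2-en-1-yl}phenol, via chalcone ethyl carbonate 4 (not isolated), via ortho-quinone methide 5 (not isolated)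
Conditions: ClCO2Et, Et3N, THF, 0 °C; then NaBH4, H2O, 0 °C to rt
Reagents that add atoms: none
Why: Reductive deoxygenation of a 2'-hydroxychalcone: hydride reduces the ketone of 4, the carbonate migrates to the new alkoxide and leaves to give ortho-quinone methide 5, and a second hydride adds 1,4 to give the 2-cinnamylphenol with the (E)-alkene conjugated to ring B.

**Step 3**
Reactants: 6 (E)-2-cinnamylphenol
Product: 7 {5-(benzyloxy)-2-[(E)-3-[3,4-bis(benzyloxy)phenyl]prop-2-en-1-yl]phenoxy}triisopropylsilane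
Conditions: TIPSCl, imidazole, DMF, rt
Reagents that add atoms: triisopropylsilyl chloride, CC(C)[Si](Cl)(C(C)C)C(C)C
Why: Standard phenol silylation; the TIPS ether keeps the electron-rich phenol out of the basic oxidising medium of the next step.

**Step 4**
Reactants: 7 TIPS-protected (E)-1,3-diarylpropene
Product: 8 (2S,3S)-2-[3,4-bis(benzyloxy)phenyl]-3-{[4-(benzyloxy)-2-(triisopropylsilyloxy)phenyl]methyl}oxirane
Conditions: L-fructose-derived Shi ketone (1,2:4,5-di-O-isopropylidene-β-L-erythro-2,3-hexodiulo-2,6-pyranose, 30 mol%), KHSO5 (as 2KHSO5·KHSO4·K2SO4), K2CO3, Bu4NHSO4 (cat.), MeCN/CH2(OMe)2/aq. Na2B4O7 buffer (pH 10.5), 0 °C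
Reagents that add atoms: potassium peroxymonosulfate, [K+].[O-]S(=O)(=O)OO
Why: Shi asymmetric epoxidation: the chiral dioxirane transfers oxygen to one face of the trans-disubstituted styrene through the spiro transition state; the L-ketone gives the (S,S)-epoxide, the mirror of the (R,R) sense of the D-fructose catalyst with trans-β-alkylstyrenes (typically 90–95% ee), and this sets the first two stereocentres.

**Step 5**
Reactants: 8 (2S,3S)-epoxide
Product: 10 (2R,3S)-7-(benzyloxy)-2-[3,4-bis(benzyloxy)phenyl]chroman-3-ol (7,3',4'-tri-O-benzylfisetinidol), via phenol epoxide 9 (not isolated)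
Conditions: Bu4NF, AcOH, THF, 0 °C; then CSA (10 mol%), CH2Cl2, −20 to 0 °C
Reagents that add atoms: none
Why: Buffered desilylation, then acid-catalysed 6-endo-tet epoxide opening by the phenol at the cation-stabilised benzylic carbon (intramolecular SN2-type etherification); inversion at C2 and retention at C3 turn the (S,S)-trans-epoxide into the 2,3-trans (2R,3S) flavan-3-ol.

**Step 6**
Reactants: 10 tri-O-benzylfisetinidol
Product: 11 (2R,3S,4S)-7-(benzyloxy)-2-[3,4-bis(benzyloxy)phenyl]-4-methoxychroman-3-ol (4β-methoxy)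
Conditions: DDQ, MeOH, CH2Cl2, 0 °C to rt
Reagents that add atoms: methanol, CO
Why: Oxidative benzylic C–H etherification: DDQ abstracts hydride from C4 (benzylic, para to the 7-benzyloxy group) and methanol traps the cation; the C4 configuration is immaterial because this centre is ionised again in step 9.

**Step 7**
Reactants: 10 tri-O-benzylfisetinidol
Product: 12 (2R,3S)-2-(3,4-dihydroxyphenyl)chroman-3,7-diol ((−)-fisetinidol)
Conditions: H2 (1 atm), Pd(OH)2/C, THF/MeOH, rt
Reagents that add atoms: none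
Why: Catalytic hydrogenolysis of the three aryl benzyl ethers; the stereocentres are not touched.

**Step 8**
Reactants: 12 (−)-fisetinidol
Product: 14 (2S,3S)-2-(3,4-dihydroxyphenyl)chroman-3,7-diol (ent-epifisetinidol), via B-ring quinone methide 13 (not isolated)
Conditions: aq. KH2PO4/K2HPO4 buffer (pH 8.5), degassed, N2, 100 °C; Sephadex LH-20 (EtOH); recovered 12 recycled
Reagents that add atoms: none
Why: Thermodynamic C2 epimerisation of a 4'-hydroxyflavan-3-ol: the 4'-phenoxide opens the C2–O1 bond to quinone methide 13, which recloses on either face, so 12 equilibrates with its C2 epimer (about 3:1 trans:cis, by analogy with catechin); C3 stays S, the 2S,3S isomer is separated and 12 is recycled.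

**Step 9**
Reactants: 11 4β-methoxy-tri-O-benzylfisetinidol; 14 ent-epifisetinidol (2 equiv, excess recovered)
Product: 16 upper-unit 7,3',4'-tri-O-benzyl derivative of the target, via flavan-4-ylium ion pair 15 (not isolated)
Conditions: 3,3'-bis(2,4,6-triisopropylphenyl)-1,1'-binaphthyl-2,2'-diyl N-triflylphosphoramide (10 mol%, the enantiomer that gives the 4β configuration), 5 Å MS, CH2Cl2/MeCN, slow addition of 11, −30 to 0 °C
Reagents that add atoms: none
Why: Proposed new method: the chiral N-triflylphosphoramide protonates the 4-OMe group and releases methanol to give benzylic cation 15 (stabilised by the para 7-benzyloxy oxygen) as a contact ion pair; the anion is held on the β face by a hydrogen bond from the 3-OH and also accepts a hydrogen bond from the 7-OH of 14, so the ortho carbon C6 (para to O1, less hindered than C8) is delivered to C4 on the 3-OH face along the quasi-axial trajectory, giving the 3,4-cis (4β) bond against the weak 3,4-trans bias of uncatalysed coupling. The catalyst is taken as whichever enantiomer is the matched partner of the 2R,3S cation; the closest known reaction type is the chiral phosphoric acid-catalysed bifunctional Friedel–Crafts alkylation of phenols and naphthols with quinone methides or benzylic cations generated in situ, together with the classical, non-cis-selective acid-mediated coupling of 4-alkoxyflavans.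

**Step 10**
Reactants: 16 tri-O-benzyl dimer
Product: 17 target
Conditions: H2 (1 atm), Pd(OH)2/C, THF/MeOH, rt
Reagents that add atoms: none
Why: Hydrogenolysis of the three remaining benzyl ethers; the diarylmethine interflavan C–C bond and all five stereocentres are stable to these conditions.

## Compound list

1 | 1-[4-(benzyloxy)-2-hydroxyphenyl]ethan-1-one | CC(=O)c1ccc(OCc2ccccc2)cc1O | starting material
2 | 3,4-bis(benzyloxy)benzaldehyde | O=Cc1ccc(OCc2ccccc2)c(OCc2ccccc2)c1 | starting material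
3 | (E)-1-[4-(benzyloxy)-2-hydroxyphenyl]-3-[3,4-bis(benzyloxy)phenyl]prop-2-en-1-one | O=C(/C=C/c1ccc(OCc2ccccc2)c(OCc2ccccc2)c1)c1ccc(OCc2ccccc2)cc1O | intermediate
4 | 2'-O-ethoxycarbonyl derivative of chalcone 3 (not isolated) | CCOC(=O)Oc1cc(OCc2ccccc2)ccc1C(=O)/C=C/c1ccc(OCc2ccccc2)c(OCc2ccccc2)c1 | intermediate
5 | 3-(benzyloxy)-6-{(E)-3-[3,4-bis(benzyloxy)phenyl]prop-2-en-1-ylidene}cyclohexa-2,4-dien-1-one (ortho-quinone methide, exocyclic alkene geometry undefined, not isolated) | O=C1C=C(OCc2ccccc2)C=CC1=C/C=C/c1ccc(OCc2ccccc2)c(OCc2ccccc2)c1 | intermediate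
6 | (E)-5-(benzyloxy)-2-{3-[3,4-bis(benzyloxy)phenyl]prop-2-en-1-yl}phenol | Oc1cc(OCc2ccccc2)ccc1C/C=C/c1ccc(OCc2ccccc2)c(OCc2ccccc2)c1 | intermediate
7 | TIPS ether of 6 | CC(C)[Si](C(C)C)(C(C)C)Oc1cc(OCc2ccccc2)ccc1C/C=C/c1ccc(OCc2ccccc2)c(OCc2ccccc2)c1 | intermediate
8 | (2S,3S)-2-[3,4-bis(benzyloxy)phenyl]-3-{[4-(benzyloxy)-2-(triisopropylsilyloxy)phenyl]methyl}oxirane | CC(C)[Si](C(C)C)(C(C)C)Oc1cc(OCc2ccccc2)ccc1C[C@@H]1O[C@H]1c1ccc(OCc2ccccc2)c(OCc2ccccc2)c1 | intermediate
9 | 5-(benzyloxy)-2-{[(2S,3S)-3-[3,4-bis(benzyloxy)phenyl]oxiran-2-yl]methyl}phenol (not isolated) | Oc1cc(OCc2ccccc2)ccc1C[C@@H]1O[C@H]1c1ccc(OCc2ccccc2)c(OCc2ccccc2)c1 | intermediate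
10 | (2R,3S)-7-(benzyloxy)-2-[3,4-bis(benzyloxy)phenyl]chroman-3-ol (2,3-trans) | C(c1ccccc1)Oc1ccc2c(c1)O[C@H](c1ccc(OCc3ccccc3)c(OCc3ccccc3)c1)[C@@H](O)C2 | intermediate
11 | (2R,3S,4S)-7-(benzyloxy)-2-[3,4-bis(benzyloxy)phenyl]-4-methoxychroman-3-ol (4β-OMe, 3,4-cis) | C(c1ccccc1)Oc1ccc2c(c1)O[C@H](c1ccc(OCc3ccccc3)c(OCc3ccccc3)c1)[C@@H](O)[C@H]2OC | intermediate
12 | (2R,3S)-2-(3,4-dihydroxyphenyl)chroman-3,7-diol, (−)-fisetinidol | Oc1ccc2c(c1)O[C@H](c1ccc(O)c(O)c1)[C@@H](O)C2 | intermediate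
13 | 4-[(2S)-3-(2,4-dihydroxyphenyl)-2-hydroxypropylidene]-2-hydroxycyclohexa-2,5-dien-1-one (ring-opened quinone methide, alkene geometry undefined, not isolated) | O[C@@H](Cc1ccc(O)cc1O)C=C1C=CC(=O)C(O)=C1 | intermediate
14 | (2S,3S)-2-(3,4-dihydroxyphenyl)chroman-3,7-diol, ent-epifisetinidol (2,3-cis) | Oc1ccc2c(c1)O[C@@H](c1ccc(O)c(O)c1)[C@@H](O)C2 | intermediate
15 | (2R,3S)-7-(benzyloxy)-2-[3,4-bis(benzyloxy)phenyl]-3-hydroxychroman-4-ylium, ion-paired with the chiral phosphoramidate (not isolated) | C(c1ccccc1)Oc1ccc2c(c1)O[C@H](c1ccc(OCc3ccccc3)c(OCc3ccccc3)c1)[C@@H](O)[CH+]2 | intermediate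
16 | upper-unit 7,3',4'-tri-O-benzyl derivative of the target (upper unit 2R,3S with 4β aryl; lower unit 2S,3S) | C(c1ccccc1)Oc1ccc2c(c1)O[C@H](c1ccc(OCc3ccccc3)c(OCc3ccccc3)c1)[C@@H](O)[C@H]2c1cc2c(cc1O)O[C@@H](c1ccc(O)c(O)c1)[C@@H](O)C2 | intermediate
17 | CNP0187520.5 | Oc1ccc2c(c1)O[C@H](c1ccc(O)c(O)c1)[C@@H](O)[C@H]2c1cc2c(cc1O)O[C@@H](c1ccc(O)c(O)c1)[C@@H](O)C2 | target

## Step count and risk

Total: 10 steps. Longest linear sequence: 9 steps (1, 2, 3, 4, 5, 7, 8, 9, 10).

The three steps most likely to fail are given in route order; step 9 is the riskiest.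

**Step 6 (DDQ oxidation at C4 of a 5-deoxyflavan).** The cation is less stabilised than in 5,7-dioxygenated flavans, and hydride abstraction at C2 or over-oxidation may compete. The fallback builds the C4 oxygen in from the chalcone. It sets out from 3 and comes back at 16.
- Chalcone 3 is protected (MOMCl, i-Pr2NEt, CH2Cl2) as (E)-1-[4-(benzyloxy)-2-(methoxymethoxy)phenyl]-3-[3,4-bis(benzyloxy)phenyl]prop-2-en-1-one F1.
- Juliá–Colonna epoxidation (poly-L-leucine, urea·H2O2, DBU, THF) gives [(2R,3S)-3-[3,4-bis(benzyloxy)phenyl]oxiran-2-yl][4-(benzyloxy)-2-(methoxymethoxy)phenyl]methanone F2.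
- HCl in MeOH/THF removes the MOM group to the 2'-hydroxy epoxy ketone F3 (not isolated), which closes 6-endo with inversion to (2R,3R)-7-(benzyloxy)-2-[3,4-bis(benzyloxy)phenyl]-3-hydroxychroman-4-one F4.
- NaBH4 in MeOH/THF gives (2R,3S,4R)-7-(benzyloxy)-2-[3,4-bis(benzyloxy)phenyl]chroman-3,4-diol F5.
- F5 is used in step 9 in place of 11; it gives the same cation 15 with water as the leaving group, and so returns to the route at 16.

**Step 8 (C2 epimerisation).** It is equilibrium-limited to roughly a quarter cis per pass, and the free catechol is air-sensitive in base. The fallback is a kinetically controlled synthesis of the lower unit in the enantiomeric series with inversion at C3. It sets out from 7 and comes back at 14.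
- Shi epoxidation of 7 with the D-fructose-derived ketone gives (2R,3R)-2-[3,4-bis(benzyloxy)phenyl]-3-{[4-(benzyloxy)-2-(triisopropylsilyloxy)phenyl]methyl}oxirane F6.
- Bu4NF/AcOH gives the (2R,3R)-phenol epoxide F7 (not isolated), which closes under CSA to (2S,3R)-7-(benzyloxy)-2-[3,4-bis(benzyloxy)phenyl]chroman-3-ol F8.
- Dess–Martin periodinane gives (2S)-7-(benzyloxy)-2-[3,4-bis(benzyloxy)phenyl]chroman-3-one F9.
- LiBH(s-Bu)3 in THF at −78 °C attacks anti to the C2 aryl and gives (2S,3S)-7-(benzyloxy)-2-[3,4-bis(benzyloxy)phenyl]chroman-3-ol F10.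
- Hydrogenolysis (H2, Pd(OH)2/C) of F10 returns to the route at 14.

**Step 9 (proposed new 4β-selective coupling).** The catalyst may fail to override the 3,4-trans preference, or C8 attack and oligomerisation may compete. The fallback is known chemistry: intramolecular coupling through a diester tether between the two 3-hydroxyls, which forces attack on the 3-OH face. It sets out from 11 and 14 and comes back at 17.
- 14 is re-benzylated on its three phenols (BnBr, K2CO3, DMF) to (2S,3S)-7-(benzyloxy)-2-[3,4-bis(benzyloxy)phenyl]chroman-3-ol F10, the same compound as in the step 8 fallback.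
- Glutaric anhydride and DMAP in pyridine give the 3-O-(4-carboxybutanoyl) ester F11.
- DCC/DMAP esterification of F11 with the 3-OH of 11 gives the mixed glutarate diester F12.
- Me3SiOTf in CH2Cl2 at −20 °C under high dilution ionises C4; the tethered ring attacks from the 3-O face to give the macrocyclic glutarate-bridged hexa-O-benzyl (4β→6) dimer F13. The tether length (glutaryl or adipoyl) is matched to C6 attack.
- i-Bu2AlH removes the tether to give the hexa-O-benzyl derivative of the target, F14.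
- Hydrogenolysis of F14 (H2, Pd(OH)2/C) returns to the route at 17.

## Further compounds

F1 | step 6 | (E)-1-[4-(benzyloxy)-2-(methoxymethoxy)phenyl]-3-[3,4-bis(benzyloxy)phenyl]prop-2-en-1-one | COCOc1cc(OCc2ccccc2)ccc1C(=O)/C=C/c1ccc(OCc2ccccc2)c(OCc2ccccc2)c1
F2 | step 6 | [(2R,3S)-3-[3,4-bis(benzyloxy)phenyl]oxiran-2-yl][4-(benzyloxy)-2-(methoxymethoxy)phenyl]methanone | COCOc1cc(OCc2ccccc2)ccc1C(=O)[C@@H]1O[C@H]1c1ccc(OCc2ccccc2)c(OCc2ccccc2)c1
F3 | step 6 | [(2R,3S)-3-[3,4-bis(benzyloxy)phenyl]oxiran-2-yl][4-(benzyloxy)-2-hydroxyphenyl]methanone (not isolated) | Oc1cc(OCc2ccccc2)ccc1C(=O)[C@@H]1O[C@H]1c1ccc(OCc2ccccc2)c(OCc2ccccc2)c1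
F4 | step 6 | (2R,3R)-7-(benzyloxy)-2-[3,4-bis(benzyloxy)phenyl]-3-hydroxychroman-4-one | C(c1ccccc1)Oc1ccc2c(c1)O[C@H](c1ccc(OCc3ccccc3)c(OCc3ccccc3)c1)[C@@H](O)C2=O
F5 | step 6 | (2R,3S,4R)-7-(benzyloxy)-2-[3,4-bis(benzyloxy)phenyl]chroman-3,4-diol | C(c1ccccc1)Oc1ccc2c(c1)O[C@H](c1ccc(OCc3ccccc3)c(OCc3ccccc3)c1)[C@@H](O)[C@@H]2O
F6 | step 8 | (2R,3R)-2-[3,4-bis(benzyloxy)phenyl]-3-{[4-(benzyloxy)-2-(triisopropylsilyloxy)phenyl]methyl}oxirane | CC(C)[Si](C(C)C)(C(C)C)Oc1cc(OCc2ccccc2)ccc1C[C@H]1O[C@@H]1c1ccc(OCc2ccccc2)c(OCc2ccccc2)c1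
F7 | step 8 | 5-(benzyloxy)-2-{[(2R,3R)-3-[3,4-bis(benzyloxy)phenyl]oxiran-2-yl]methyl}phenol (not isolated) | Oc1cc(OCc2ccccc2)ccc1C[C@H]1O[C@@H]1c1ccc(OCc2ccccc2)c(OCc2ccccc2)c1
F8 | step 8 | (2S,3R)-7-(benzyloxy)-2-[3,4-bis(benzyloxy)phenyl]chroman-3-ol | C(c1ccccc1)Oc1ccc2c(c1)O[C@@H](c1ccc(OCc3ccccc3)c(OCc3ccccc3)c1)[C@H](O)C2
F9 | step 8 | (2S)-7-(benzyloxy)-2-[3,4-bis(benzyloxy)phenyl]chroman-3-one | C(c1ccccc1)Oc1ccc2c(c1)O[C@@H](c1ccc(OCc3ccccc3)c(OCc3ccccc3)c1)C(=O)C2
F10 | step 8 | (2S,3S)-7-(benzyloxy)-2-[3,4-bis(benzyloxy)phenyl]chroman-3-ol | C(c1ccccc1)Oc1ccc2c(c1)O[C@@H](c1ccc(OCc3ccccc3)c(OCc3ccccc3)c1)[C@@H](O)C2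
F11 | step 9 | 5-{[(2S,3S)-7-(benzyloxy)-2-[3,4-bis(benzyloxy)phenyl]chroman-3-yl]oxy}-5-oxopentanoic acid | C(c1ccccc1)Oc1ccc2c(c1)O[C@@H](c1ccc(OCc3ccccc3)c(OCc3ccccc3)c1)[C@@H](OC(=O)CCCC(O)=O)C2
F12 | step 9 | mixed glutarate diester of F10 (3-O) and 11 (3-O) | C(c1ccccc1)Oc1ccc2c(c1)O[C@H](c1ccc(OCc3ccccc3)c(OCc3ccccc3)c1)[C@@H](OC(=O)CCCC(=O)O[C@H]1Cc3ccc(OCc4ccccc4)cc3O[C@H]1c1ccc(OCc3ccccc3)c(OCc3ccccc3)c1)[C@H]2OC
F13 | step 9 | macrocyclic 3-O,3-O-glutarate-bridged hexa-O-benzyl derivative of the target | C(c1ccccc1)Oc1ccc2c(c1)O[C@H](c1ccc(OCc3ccccc3)c(OCc3ccccc3)c1)[C@@H](OC(=O)CCCC9=O)[C@H]2c1cc2c(cc1OCc1ccccc1)O[C@@H](c1ccc(OCc3ccccc3)c(OCc3ccccc3)c1)[C@@H](O9)C2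
F14 | step 9 | hexa-O-benzyl derivative of the target | C(c1ccccc1)Oc1ccc2c(c1)O[C@H](c1ccc(OCc3ccccc3)c(OCc3ccccc3)c1)[C@@H](O)[C@H]2c1cc2c(cc1OCc1ccccc1)O[C@@H](c1ccc(OCc3ccccc3)c(OCc3ccccc3)c1)[C@@H](O)C2
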